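**Assumptions (one line each):** β‑Eudesmol and obovatol are both sold as natural‑product reagents, so I treat them as commercial. The 4‑O‑aryl configuration in the target is 4α‑O (equatorial) with 4β‑CH3 (axial), read directly from the SMILES.

## Retrosynthetic overview
1. The only disconnection is the tertiary C4–O aryl ether. It is cut back to the exocyclic 4(15)‑alkene of β‑eudesmol (1) and the catechol OH of obovatol (2), by Markovnikov hydroaryloxylation.
2. No ring is built. The trans‑decalin, with C5, C7 and C10 already set, comes from β‑eudesmol. Both aryl rings and the diaryl ether come from obovatol.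
3. The only stereocenter created is C4, and it is set in the coupling step.

## Route

**Step 1**
Reactants: 1 (β‑eudesmol, 1.5 equiv) and 2 (obovatol, 1.0 equiv)
Product: 3 (eudesobovatol A)
Conditions: HNTf2 (5 mol %), 4 Å MS, CH2Cl2, –20 °C, 1–2 h. The reaction is quenched with Et3N at low temperature before warming, then purified by chromatography.
Reagents that add atoms: none (HNTf2 is a catalyst and no atoms of it end up in the product).
Why:
- Protonation of the 1,1‑disubstituted exocyclic alkene gives the tertiary C4 cation. The most accessible phenol OH of 2 traps it as the ether: a Brønsted‑acid Markovnikov hydroaryloxylation.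
- Obovatol's C1‑OH is the only phenol with a free ortho position. Its C2‑OH is flanked by OH and OAr, so the bulky cation goes to C1‑OH, which is the oxygen carrying the terpene in the target.
- The new C4 stereocenter is set by face selectivity. The β‑face of the cation is shielded by the axial 10β‑methyl (1,3‑diaxial), so the phenol attacks from the α‑face. This gives 4α‑OAr (equatorial) and 4β‑CH3, matching the target.
- Low temperature and a short reaction time keep the step under kinetic control, so the tertiary ether does not re‑ionize and epimerize or eliminate to α/γ‑eudesmol.
- C5, C7 and C10 are untouched. The 11‑OH (tertiary alcohol), the two allyl groups, the diaryl ether and the free 2‑OH tolerate catalytic acid at –20 °C.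
- Atom check: C15H26O + C18H18O3 = C33H44O4, the formula of the target, with nothing lost.

## Compound list
1 | β‑Eudesmol, (2R,4aR,8aS)‑decahydro‑α,α,4a‑trimethyl‑8‑methylene‑2‑naphthalenemethanol (5α‑H, 10β‑CH3, 7β‑C(CH3)2OH) | C=C3CCC[C@]4(C)CC[C@@H](C(C)(C)O)C[C@H]43 | starting material
2 | Obovatol, 5‑allyl‑3‑(4‑allylphenoxy)benzene‑1,2‑diol | C=CCc1ccc(Oc2cc(CC=C)cc(O)c2O)cc1 | starting material
3 | Eudesobovatol A, (4R,5R,7R,10R)‑4‑O‑aryl‑eudesmane‑4,11‑diol with the aryl group being 5‑allyl‑3‑(4‑allylphenoxy)‑2‑hydroxyphenyl | C=CCc1ccc(Oc2cc(CC=C)cc(O[C@]3(C)CCC[C@]4(C)CC[C@@H](C(C)(C)O)C[C@H]43)c2O)cc1 | target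

## Summary
- Total step count: 1.
- Longest linear sequence: 1 step from commercial compounds 1 and 2.
- The route is a single operation, so I list the three most likely failure points inside it instead of three separate steps.

1. **Regioselectivity (C1‑O vs C2‑O alkylation) and C‑alkylation.**
   - Fallback: build the aromatic piece from a fully protected pyrogallol. Make the 3‑aryloxy‑2‑O‑allyl‑5‑bromophenol by Chan–Lam coupling, form the tertiary ether on the single free phenol, then remove the O‑allyl group with Pd(0) and morpholine. Install the two allyl groups by Pd‑catalysed coupling with allyl‑Bpin.
2. **C4 configuration and elimination.** Acid can epimerize the ether to the more stable 4β‑OAr isomer, or dehydrate and isomerize the alkene to α/γ‑eudesmol.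
   - Fallback: use an irreversible radical‑polar crossover hydroalkoxylation (Co(salen), an N‑fluoropyridinium oxidant, PhSiH3) on the catechol with both OH groups protected as a cyclic carbonate. This bypasses acid and avoids oxidizing the free catechol. Then open the carbonate with K2CO3/MeOH.
3. **Chemoselectivity toward obovatol's allyl groups and the free catechol.** The allyl groups can isomerize or add H+, and the catechol can be oxidized.
   - Fallback: switch to a bromo analogue of obovatol, carry out the ether formation on it, and introduce both allyl groups last by Suzuki or Stille coupling with allyl‑Bpin.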